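## Retrosynthetic overview

1. Feature: in ring A of the apigenin half, C8a carries O1 and lies directly between the biaryl carbon C8 and the carbonyl-bearing C4a. With iodine on C4a this is an ortho-iodophenol. It derives from a 2-aryl-5-benzyloxyresorcinol whose two open ring positions are equivalent, so a single iodination defines it.
2. Last disconnection: ring C of the apigenin half is opened at C4a–C4, C4–C3 and O1–C2, giving that iodophenol, CO and 4-benzyloxyphenylacetylene.
3. Before it: the C6–C8'' biaryl bond goes back to a 6-iodoacacetin dibenzyl ether and a 4-benzyloxy-2,6-bis(methoxymethoxy)phenylboronate made from phloroglucinol.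
4. The C6 iodide is set while the 5-OH is still free, because a 5,7-dibenzyl ether would be iodinated at C8. The order is therefore 7-O-benzylation, iodination, 5-O-benzylation.
5. Ring order: the acacetin chromenone and all benzene rings are bought, and ring C of the apigenin half is the only ring built. Hydrogenolysis of four benzyl ethers ends the route.

Key step: step 11

Assumption: the target SMILES carries no axial descriptor, so the 6,8''-biaryl axis is formed without control of its configuration.

## Route

Step 1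
Reactants: 1 acacetin
Product: 2 7-(benzyloxy)-5-hydroxy-2-(4-methoxyphenyl)chromen-4-one
Conditions: BnBr (1.05 equiv), K2CO3, DMF, rt
Reagents that add atoms: benzyl bromide, BrCc1ccccc1
Why: Williamson etherification, in which the free and more acidic 7-OH reacts while the 5-OH, hydrogen-bonded to the C4 carbonyl, stays untouched by one equivalent of BnBr under mild base.

Step 2
Reactants: 2 7-(benzyloxy)-5-hydroxy-2-(4-methoxyphenyl)chromen-4-one
Product: 3 7-(benzyloxy)-5-hydroxy-6-iodo-2-(4-methoxyphenyl)chromen-4-one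
Conditions: NIS (1.1 equiv), DMF, rt, dark
Reagents that add atoms: N-iodosuccinimide, O=C1CCC(=O)N1I
Why: Electrophilic aromatic iodination under neutral conditions, where 5-hydroxy-7-alkoxyflavones react ortho to the chelated phenol at C6 whereas the 5,7-dialkyl ethers react at C8, which is why iodine goes in before the second benzylation.

Step 3
Reactants: 3 7-(benzyloxy)-5-hydroxy-6-iodo-2-(4-methoxyphenyl)chromen-4-one
Product: 4 5,7-bis(benzyloxy)-6-iodo-2-(4-methoxyphenyl)chromen-4-one
Conditions: BnBr (3 equiv), K2CO3, DMF, 60 °C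
Reagents that add atoms: benzyl bromide, BrCc1ccccc1
Why: Williamson etherification under forcing conditions breaks the chelate and caps the hindered 5-OH, and the aryl iodide and the pyranone are inert to carbonate.

Step 4
Reactants: 5 phloroglucinol
Product: 6 5-(benzyloxy)benzene-1,3-diol
Conditions: 5 (3 equiv), BnBr (1 equiv), K2CO3 (1 equiv), DMF, rt
Reagents that add atoms: benzyl bromide, BrCc1ccccc1
Why: Statistical Williamson mono-O-alkylation, in which an excess of the cheap water-soluble triol suppresses further benzylation and is washed out with water, and the polar aprotic medium favours O- over C-benzylation.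

Step 5
Reactants: 6 5-(benzyloxy)benzene-1,3-diol
Product: 7 1-(benzyloxy)-3,5-bis(methoxymethoxy)benzene
Conditions: MOMCl (2.5 equiv), iPr2NEt, CH2Cl2, 0 °C to rt
Reagents that add atoms: chloromethyl methyl ether, COCCl
Why: O-alkylation of both phenols with the hard electrophile MOMCl gives acetal ethers that are orthogonal to benzyl and act as directing groups in the next step.

Step 6
Reactants: 7 1-(benzyloxy)-3,5-bis(methoxymethoxy)benzene
Product: 9 2-[4-(benzyloxy)-2,6-bis(methoxymethoxy)phenyl]-4,4,5,5-tetramethyl-1,3,2-dioxaborolane, via aryllithium 8 (not isolated)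
Conditions: n-BuLi (1.15 equiv), THF, 0 °C; then iPrOBpin, −78 °C to rt
Reagents that add atoms: 2-isopropoxy-4,4,5,5-tetramethyl-1,3,2-dioxaborolane, CC(C)OB1OC(C)(C)C(C)(C)O1; n-butyllithium, [Li]CCCC (lithium of 8 only)
Why: Directed ortho-metalation followed by borylation, in which the CH flanked by two chelating MOM ethers is lithiated in preference to the CH positions flanked by one MOM ether and the weakly coordinating benzyl ether, and the symmetric product can be purified from any unsymmetric isomer at this stage.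

Step 7
Reactants: 4 5,7-bis(benzyloxy)-6-iodo-2-(4-methoxyphenyl)chromen-4-one; 9 2-[4-(benzyloxy)-2,6-bis(methoxymethoxy)phenyl]-4,4,5,5-tetramethyl-1,3,2-dioxaborolane
Product: 10 5,7-bis(benzyloxy)-6-[4-(benzyloxy)-2,6-bis(methoxymethoxy)phenyl]-2-(4-methoxyphenyl)chromen-4-one
Conditions: 9 (1.5–2 equiv), Pd(OAc)2 (10 mol %), SPhos (20 mol %), K3PO4, toluene/H2O 10:1, 90 °C
Reagents that add atoms: none
Why: Suzuki–Miyaura coupling, in which the bulky electron-rich biarylphosphine gives a monoligated zerovalent palladium that inserts into the hindered C6–I bond and still allows transmetalation and reductive elimination to a biaryl with four ortho oxygen substituents, while the excess of 9 covers loss by protodeboronation.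

Step 8
Reactants: 10 5,7-bis(benzyloxy)-6-[4-(benzyloxy)-2,6-bis(methoxymethoxy)phenyl]-2-(4-methoxyphenyl)chromen-4-one
Product: 11 5,7-bis(benzyloxy)-6-[4-(benzyloxy)-2,6-dihydroxyphenyl]-2-(4-methoxyphenyl)chromen-4-one
Conditions: HCl (cat.), MeOH/THF, 45 °C
Reagents that add atoms: none
Why: Acid-catalysed transacetalisation of the two MOM acetals to methanol frees the symmetric resorcinol, while the aryl benzyl ethers, the methyl ether and the pyranone tolerate dilute methanolic HCl.

Step 9
Reactants: 11 5,7-bis(benzyloxy)-6-[4-(benzyloxy)-2,6-dihydroxyphenyl]-2-(4-methoxyphenyl)chromen-4-one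
Product: 12 5,7-bis(benzyloxy)-6-[4-(benzyloxy)-2,6-dihydroxy-3-iodophenyl]-2-(4-methoxyphenyl)chromen-4-one
Conditions: NIS (1.0 equiv, slow addition), CH2Cl2/MeCN, −20 to 0 °C
Reagents that add atoms: N-iodosuccinimide, O=C1CCC(=O)N1I
Why: Electrophilic aromatic iodination, in which the free resorcinol ring is by far the most electron-rich arene of 11, its position between the hydroxyls is blocked by the flavone and its two remaining CH positions are related by symmetry, so one equivalent of NIS in the cold should give a single mono-iodide with iodine between OH and OBn.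

Step 10
Reactants: 13 4-(benzyloxy)benzaldehyde
Product: 14 1-(benzyloxy)-4-ethynylbenzene
Conditions: dimethyl (1-diazo-2-oxopropyl)phosphonate (1.2 equiv), K2CO3, MeOH/THF, rt
Reagents that add atoms: dimethyl (1-diazo-2-oxopropyl)phosphonate, COP(=O)(OC)C(=[N+]=[N-])C(C)=O
Why: Ohira–Bestmann variant of the Seyferth–Gilbert homologation, in which methanolysis frees the diazomethylphosphonate anion, this olefinates the non-enolisable aldehyde, and loss of N2 with a 1,2-hydride shift gives the terminal alkyne without harm to the benzyl ether.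

Step 11
Reactants: 12 5,7-bis(benzyloxy)-6-[4-(benzyloxy)-2,6-dihydroxy-3-iodophenyl]-2-(4-methoxyphenyl)chromen-4-one; 14 1-(benzyloxy)-4-ethynylbenzene; 15 carbon monoxide
Product: 18 5,7-bis(benzyloxy)-6-{5-(benzyloxy)-2-[4-(benzyloxy)phenyl]-7-hydroxy-4-oxochromen-8-yl}-2-(4-methoxyphenyl)chromen-4-one, via ynone 16 (not isolated), via enaminone 17 (not isolated)
Conditions: 14 (1.5 equiv), PdCl2(PPh3)2 (10 mol %), CuI (5 mol %), CO (5 bar), Et2NH/DMF 1:2, 60 °C
Reagents that add atoms: carbon monoxide (compound 15), [C-]#[O+]; diethylamine, CCNCC (held only in 17 and released again)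
Why: Zerovalent palladium, formed from PdCl2(PPh3)2 by amine and alkyne, inserts into the C–I bond of 12, the electron-rich aryl group migrates to coordinated CO to make C4a–C4, and the copper acetylide of 14 transfers its alkynyl group so that reductive elimination makes C4–C3 and releases ynone 16. The closest known reaction type is the palladium-catalysed carbonylative Sonogashira annulation of 2-iodophenols with aryl acetylenes in secondary-amine media, an established flavone synthesis. Ring C closes in the 6-endo mode: Et2NH adds to the β-carbon of the ynone to give enaminone 17, the neighbouring phenol then attacks that carbon in a 6-endo-trig addition–elimination that forms O1–C2 and expels Et2NH, and this detour bypasses the 5-exo-dig closure that would give the aurone. No stereocentre is formed. The 8-linkage needs no reagent control, because only the hydroxyl lying between the biaryl carbon and the acyl-bearing carbon is ortho to the ynone, the oxygen on the other side of it is benzylated, and the second hydroxyl is para to the acyl group and simply ends as the 7-OH. The step also needs CO insertion to outrun direct alkynylation (the path to a 2-arylbenzofuran) and alkynyl transfer to outrun aminolysis of the acylpalladium, which the electron-rich migrating aryl group, the CO overpressure, the copper acetylide and the two ortho substituents that shield the acyl carbon from Et2NH should secure.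

Step 12
Reactants: 18 5,7-bis(benzyloxy)-6-{5-(benzyloxy)-2-[4-(benzyloxy)phenyl]-7-hydroxy-4-oxochromen-8-yl}-2-(4-methoxyphenyl)chromen-4-one
Product: 19 5,7-dihydroxy-6-[5,7-dihydroxy-2-(4-hydroxyphenyl)-4-oxochromen-8-yl]-2-(4-methoxyphenyl)chromen-4-one (CNP0302154.0)
Conditions: H2 (1 atm), 10% Pd/C, THF/MeOH, rt
Reagents that add atoms: none
Why: Catalytic hydrogenolysis cleaves the four O–CH2Ph bonds at ambient pressure, conditions under which the aryl methyl ether and the conjugated C2–C3 double bonds of both flavone units are normally retained.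

## Compound list

1 | acacetin | COc1ccc(-c2cc(=O)c3c(O)cc(O)cc3o2)cc1 | starting material
2 | 7-(benzyloxy)-5-hydroxy-2-(4-methoxyphenyl)chromen-4-one | COc1ccc(-c2cc(=O)c3c(O)cc(OCc4ccccc4)cc3o2)cc1 | intermediate
3 | 7-(benzyloxy)-5-hydroxy-6-iodo-2-(4-methoxyphenyl)chromen-4-one | COc1ccc(-c2cc(=O)c3c(O)c(I)c(OCc4ccccc4)cc3o2)cc1 | intermediate
4 | 5,7-bis(benzyloxy)-6-iodo-2-(4-methoxyphenyl)chromen-4-one | COc1ccc(-c2cc(=O)c3c(OCc4ccccc4)c(I)c(OCc4ccccc4)cc3o2)cc1 | intermediate
5 | phloroglucinol | Oc1cc(O)cc(O)c1 | starting material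
6 | 5-(benzyloxy)benzene-1,3-diol | Oc1cc(O)cc(OCc2ccccc2)c1 | intermediate
7 | 1-(benzyloxy)-3,5-bis(methoxymethoxy)benzene | COCOc1cc(OCOC)cc(OCc2ccccc2)c1 | intermediate
8 | [4-(benzyloxy)-2,6-bis(methoxymethoxy)phenyl]lithium | [Li]c1c(OCOC)cc(OCc2ccccc2)cc1OCOC | intermediate (not isolated)
9 | 2-[4-(benzyloxy)-2,6-bis(methoxymethoxy)phenyl]-4,4,5,5-tetramethyl-1,3,2-dioxaborolane | COCOc1cc(OCc2ccccc2)cc(OCOC)c1B1OC(C)(C)C(C)(C)O1 | intermediate
10 | 5,7-bis(benzyloxy)-6-[4-(benzyloxy)-2,6-bis(methoxymethoxy)phenyl]-2-(4-methoxyphenyl)chromen-4-one | COc1ccc(-c2cc(=O)c3c(OCc4ccccc4)c(-c4c(OCOC)cc(OCc5ccccc5)cc4OCOC)c(OCc4ccccc4)cc3o2)cc1 | intermediate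
11 | 5,7-bis(benzyloxy)-6-[4-(benzyloxy)-2,6-dihydroxyphenyl]-2-(4-methoxyphenyl)chromen-4-one | COc1ccc(-c2cc(=O)c3c(OCc4ccccc4)c(-c4c(O)cc(OCc5ccccc5)cc4O)c(OCc4ccccc4)cc3o2)cc1 | intermediate
12 | 5,7-bis(benzyloxy)-6-[4-(benzyloxy)-2,6-dihydroxy-3-iodophenyl]-2-(4-methoxyphenyl)chromen-4-one | COc1ccc(-c2cc(=O)c3c(OCc4ccccc4)c(-c4c(O)cc(OCc5ccccc5)c(I)c4O)c(OCc4ccccc4)cc3o2)cc1 | intermediate
13 | 4-(benzyloxy)benzaldehyde | O=Cc1ccc(OCc2ccccc2)cc1 | starting material
14 | 1-(benzyloxy)-4-ethynylbenzene | C#Cc1ccc(OCc2ccccc2)cc1 | intermediate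
15 | carbon monoxide | [C-]#[O+] | starting material
16 | 5,7-bis(benzyloxy)-6-{4-(benzyloxy)-3-[3-(4-benzyloxyphenyl)prop-2-ynoyl]-2,6-dihydroxyphenyl}-2-(4-methoxyphenyl)chromen-4-one | COc1ccc(-c2cc(=O)c3c(OCc4ccccc4)c(-c4c(O)cc(OCc5ccccc5)c(C(=O)C#Cc5ccc(OCc6ccccc6)cc5)c4O)c(OCc4ccccc4)cc3o2)cc1 | intermediate (not isolated)
17 | 5,7-bis(benzyloxy)-6-{4-(benzyloxy)-3-[(E)-3-(4-benzyloxyphenyl)-3-(diethylamino)prop-2-enoyl]-2,6-dihydroxyphenyl}-2-(4-methoxyphenyl)chromen-4-one | COc1ccc(-c2cc(=O)c3c(OCc4ccccc4)c(-c4c(O)cc(OCc5ccccc5)c(C(=O)/C=C(/N(CC)CC)c5ccc(OCc6ccccc6)cc5)c4O)c(OCc4ccccc4)cc3o2)cc1 | intermediate (not isolated)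
18 | 5,7-bis(benzyloxy)-6-{5-(benzyloxy)-2-[4-(benzyloxy)phenyl]-7-hydroxy-4-oxochromen-8-yl}-2-(4-methoxyphenyl)chromen-4-one | COc1ccc(-c2cc(=O)c3c(OCc4ccccc4)c(-c4c(O)cc(OCc5ccccc5)c5c(=O)cc(-c6ccc(OCc7ccccc7)cc6)oc45)c(OCc4ccccc4)cc3o2)cc1 | intermediate
19 | 5,7-dihydroxy-6-[5,7-dihydroxy-2-(4-hydroxyphenyl)-4-oxochromen-8-yl]-2-(4-methoxyphenyl)chromen-4-one (CNP0302154.0) | COc1ccc(-c2cc(=O)c3c(O)c(-c4c(O)cc(O)c5c(=O)cc(-c6ccc(O)cc6)oc45)c(O)cc3o2)cc1 | target

## Step count and risks

Total step count: 12.
Longest linear sequence: 8 steps (1, 2, 3, 7, 8, 9, 11, 12 from acacetin). The phloroglucinol branch (4, 5, 6, 7, 8, 9, 11, 12) is equally long.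

Steps most likely to fail:

**Step 11.** Oxidative addition into the doubly ortho-substituted, phenoxide-rich C–I bond may be too slow under CO. Alkyne dimerisation, alkynylation without CO uptake followed by furan closure, or aminolysis of the acylpalladium could then take over.
- The fallback sets out from 12 and comes back at 18. It brings in the carbonyl carbon as part of an acetyl group, without CO.
- Stille coupling of 12 with tributyl(1-ethoxyvinyl)stannane (PdCl2(PPh3)2, dioxane, 90 °C) should give the 1-ethoxyvinyl arene F1.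
- Dilute HCl in THF should hydrolyse it to the methyl ketone F2.
- The lithium polyanion of F2 (LiHMDS, 5 equiv, THF, −78 °C) is C-acylated with 4-(benzyloxy)benzoyl chloride, a direct variant of the Baker–Venkataraman sequence, to the 1,3-diketone F3.
- Catalytic TsOH in warm toluene closes ring C by cyclodehydration to 18.
- The acetyl group sits where the iodine was, so the regiochemical argument is unchanged.

**Step 7.** Protodeboronation of the electron-rich 2,6-dialkoxyarylboronate may outrun the slow transmetalation between two doubly ortho-substituted partners, and hydrodeiodination of the flavone may accompany it.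
- The fallback sets out from 7 and 4 and comes back at 10. It replaces boron by zinc and excludes water.
- Compound 7 is lithiated as in step 6 to 8, and ZnCl2 (THF, 0 °C) converts this into the arylzinc chloride F4.
- F4 is joined to 4 by Negishi coupling (Pd2(dba)3, RuPhos, THF, 65 °C). This catalyst system is suited to biaryls with four ortho substituents, and the flavone carbonyl tolerates the arylzinc.

**Step 6.** Lithiation may spread over the site between the two MOM ethers and the two sites between a MOM ether and the benzyl ether. Benzylic deprotonation with Wittig rearrangement may also compete.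
- The fallback sets out from 6 and comes back at 9. It fixes the position by electrophilic substitution instead of deprotonation.
- I2 and NaHCO3 in THF/H2O at 0 °C, conditions that place iodine between the two hydroxyls of resorcinols, should give 5-(benzyloxy)-2-iodobenzene-1,3-diol F5.
- MOMCl and iPr2NEt convert it into 5-(benzyloxy)-2-iodo-1,3-bis(methoxymethoxy)benzene F6.
- Iodine–magnesium exchange with iPrMgCl·LiCl (THF, −20 °C) gives the arylmagnesium chloride F7, and iPrOBpin traps it as 9.
- No alkyllithium base meets the benzyl ether on this path.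

## Further compounds

F1 | step 11 | 5,7-bis(benzyloxy)-6-[4-(benzyloxy)-3-(1-ethoxyvinyl)-2,6-dihydroxyphenyl]-2-(4-methoxyphenyl)chromen-4-one | COc1ccc(-c2cc(=O)c3c(OCc4ccccc4)c(-c4c(O)cc(OCc5ccccc5)c(C(=C)OCC)c4O)c(OCc4ccccc4)cc3o2)cc1
F2 | step 11 | 6-[3-acetyl-4-(benzyloxy)-2,6-dihydroxyphenyl]-5,7-bis(benzyloxy)-2-(4-methoxyphenyl)chromen-4-one | COc1ccc(-c2cc(=O)c3c(OCc4ccccc4)c(-c4c(O)cc(OCc5ccccc5)c(C(C)=O)c4O)c(OCc4ccccc4)cc3o2)cc1
F3 | step 11 | 1-{6-(benzyloxy)-3-[5,7-bis(benzyloxy)-2-(4-methoxyphenyl)-4-oxochromen-6-yl]-2,4-dihydroxyphenyl}-3-[4-(benzyloxy)phenyl]propane-1,3-dione | COc1ccc(-c2cc(=O)c3c(OCc4ccccc4)c(-c4c(O)cc(OCc5ccccc5)c(C(=O)CC(=O)c5ccc(OCc6ccccc6)cc5)c4O)c(OCc4ccccc4)cc3o2)cc1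
F4 | step 7 | [4-(benzyloxy)-2,6-bis(methoxymethoxy)phenyl]zinc chloride | Cl[Zn]c1c(OCOC)cc(OCc2ccccc2)cc1OCOC
F5 | step 6 | 5-(benzyloxy)-2-iodobenzene-1,3-diol | Oc1cc(OCc2ccccc2)cc(O)c1I
F6 | step 6 | 5-(benzyloxy)-2-iodo-1,3-bis(methoxymethoxy)benzene | COCOc1cc(OCc2ccccc2)cc(OCOC)c1I
F7 | step 6 | [4-(benzyloxy)-2,6-bis(methoxymethoxy)phenyl]magnesium chloride | Cl[Mg]c1c(OCOC)cc(OCc2ccccc2)cc1OCOC
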